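Ring A, numbered C1 (OMe), C2 (H), C3 (OH), C4 (H), C5 (arylethyl arm) and C6 (benzyl), is a resorcinol with two unlike oxygens and two adjacent carbon substituents. It is cut into a four-carbon vinylketene (C1, C6, C5, C4) and a two-carbon oxygenated alkyne (C2, C3). Heating a cyclobutenone with (triisopropylsiloxy)ethyne forms C1–C2, C3–C4 and C1–C6 in one operation and delivers ring A with the C1 oxygen free and the C3 oxygen silylated, so that only O1 can be methylated afterwards. The precursor is a racemic cyclobut-2-enone carrying the arylethyl arm on its carbon 3 and the benzyl group on its carbon 4, both outer phenols being benzyl ethers.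

Key step: step 7

Remark: the target has no stereocentre, so the compound required is a single achiral substance and the racemic centre of the cyclobutenones is erased in step 7; the given structures of precursor and product were checked against the mechanism and needed no correction; O-benzylated acid 1 is taken as purchasable, which saves a benzylation and a saponification.

Step 1
Reactants: 1 3-[4-(benzyloxy)phenyl]propanoic acid
Product: 2 3-[4-(benzyloxy)phenyl]propanoyl chloride
Conditions: (COCl)2, cat. DMF, CH2Cl2, 0 °C → rt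
Reagents that add atoms: oxalyl chloride, ClC(=O)C(Cl)=O
Why: Acid chloride formation through the catalytic Vilsmeier-type chloroiminium species is mild and should leave the aryl benzyl ether untouched.

Step 2
Reactants: 2 3-[4-(benzyloxy)phenyl]propanoyl chloride; 3 ethoxyacetylene
Product: 5 rac-4-[4-(benzyloxy)benzyl]-3-ethoxycyclobut-2-en-1-one, via ketene 4 (not isolated)
Conditions: 3 (3 equiv), Et3N, Et2O, 0 °C → rt, 2 added slowly
Reagents that add atoms: none
Why: Dehydrochlorination gives aldoketene 4, which should undergo the ketene–alkoxyalkyne [2+2] cycloaddition with the nucleophilic terminal alkyne carbon bonding to the ketene carbonyl carbon, so that the ethoxy carbon lies next to the benzyl-bearing carbon and the single stereocentre forms racemic.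

Step 3
Reactants: 6 2-(2-hydroxyphenyl)ethanol
Product: 7 2-[2-(benzyloxy)phenyl]ethan-1-ol
Conditions: BnBr, K2CO3, acetone, reflux
Reagents that add atoms: benzyl bromide, BrCc1ccccc1
Why: Williamson etherification under carbonate base should alkylate only the phenol, since the primary alcohol is not deprotonated.

Step 4
Reactants: 7 2-[2-(benzyloxy)phenyl]ethan-1-ol
Product: 8 1-(benzyloxy)-2-(2-bromoethyl)benzene
Conditions: CBr4, PPh3, CH2Cl2, 0 °C → rt
Reagents that add atoms: carbon tetrabromide, BrC(Br)(Br)Br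
Why: The Appel reaction converts the primary alcohol into the bromide under neutral conditions that spare the benzyl ether.

Step 5
Reactants: 8 1-(benzyloxy)-2-(2-bromoethyl)benzene; 5 rac-4-[4-(benzyloxy)benzyl]-3-ethoxycyclobut-2-en-1-one
Product: 11 rac-4-[4-(benzyloxy)benzyl]-3-{2-[2-(benzyloxy)phenyl]ethyl}cyclobut-2-en-1-one, via Grignard reagent 9 (not isolated), via cyclobutenol adduct 10 (not isolated)
Conditions: Mg, THF, rt; then 5, THF, –78 → 0 °C; then 1 M HCl, 0 °C → rt
Reagents that add atoms: water, O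
Why: Grignard 1,2-addition to the vinylogous ester carbonyl (enolisation would create an antiaromatic cyclobutadienolate and is disfavoured) followed by acid hydrolysis of the enol ether with loss of water (Stork–Danheiser-type carbonyl transposition) should give the 3-substituted cyclobutenone, the ring stereocentre staying racemic and the carbinol centre being lost.

Step 6
Reactants: 12 ethyl formate
Product: 15 (triisopropylsiloxy)ethyne, via dibromoenolate 13 (not isolated), via lithium ethynolate 14 (not isolated)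
Conditions: CH2Br2, LiTMP, THF, –78 °C; LiHMDS; n-BuLi, –78 °C → rt; TIPSCl, –78 °C → rt
Reagents that add atoms: dibromomethane, BrCBr; triisopropylsilyl chloride, CC(C)[Si](Cl)(C(C)C)C(C)C
Why: This is the Kowalski ester-to-ynolate homologation applied to the simplest ester, in which dibromomethyllithium adds to the formate, base gives enolate 13, bromine–lithium exchange and 1,2-shift in the carbenoid give ynolate 14, and the bulky silyl chloride is expected to silylate on oxygen (ynolate O-silylation).

Step 7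
Reactants: 11 rac-4-[4-(benzyloxy)benzyl]-3-{2-[2-(benzyloxy)phenyl]ethyl}cyclobut-2-en-1-one; 15 (triisopropylsiloxy)ethyne
Product: 20 2-[4-(benzyloxy)benzyl]-3-{2-[2-(benzyloxy)phenyl]ethyl}-5-(triisopropylsiloxy)phenol, via vinylketene 16 (not isolated), via vinylcyclobutenone 17 (not isolated), via dienylketene 18 (not isolated), via cyclohexadienone 19 (not isolated)
Conditions: 15 (2 equiv), toluene, 80 °C, then 110 °C
Reagents that add atoms: none
Why: Thermal 4π-electrocyclic opening of 11 should give vinylketene 16 with the benzyl arm rotating outward, and its ketene C=C adds [2+2] to the electron-rich alkyne to give vinylcyclobutenone 17; a second 4π opening gives dienylketene 18, 6π-electrocyclisation gives dienone 19, and tautomerisation gives phenol 20. This is the Danheiser benzannulation in its siloxyalkyne form, a known reaction type for alkyl-substituted cyclobutenones. Ring A is closed by disrotatory 6π-electrocyclisation of the ketene carbon onto the alkene terminus (C1–C6), after C1–C2 and C3–C4 have been made in the [2+2] event. No stereocentre is created, and the racemic centre of 11 disappears on aromatisation. The one selectivity needed is the orientation of the [2+2] addition, and polarity secures it: the unsubstituted, nucleophilic alkyne carbon bonds to the electrophilic ketene carbon, so the silyloxy carbon ends meta to the new hydroxyl and the benzyl-bearing carbon ortho to it. The benzyl ethers and the saturated arms should be inert at these temperatures.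

Step 8
Reactants: 20 2-[4-(benzyloxy)benzyl]-3-{2-[2-(benzyloxy)phenyl]ethyl}-5-(triisopropylsiloxy)phenol
Product: 21 2-[4-(benzyloxy)benzyl]-3-{2-[2-(benzyloxy)phenyl]ethyl}-1-methoxy-5-(triisopropylsiloxy)benzene
Conditions: MeI, K2CO3, acetone, reflux
Reagents that add atoms: iodomethane, CI
Why: Williamson O-methylation of the only free phenol under anhydrous carbonate conditions should leave the aryl triisopropylsilyl ether and the benzyl ethers in place.

Step 9
Reactants: 21 2-[4-(benzyloxy)benzyl]-3-{2-[2-(benzyloxy)phenyl]ethyl}-1-methoxy-5-(triisopropylsiloxy)benzene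
Product: 22 4-[4-(benzyloxy)benzyl]-3-{2-[2-(benzyloxy)phenyl]ethyl}-5-methoxyphenol
Conditions: TBAF, THF, 0 °C → rt; aq. NH4Cl
Reagents that add atoms: none
Why: Fluoride-induced desilylation of the aryl silyl ether, driven by Si–F bond formation, is selective over benzyl and methyl ethers.

Step 10
Reactants: 22 4-[4-(benzyloxy)benzyl]-3-{2-[2-(benzyloxy)phenyl]ethyl}-5-methoxyphenol
Product: 23 3-[2-(2-hydroxyphenyl)ethyl]-4-(4-hydroxybenzyl)-5-methoxyphenol
Conditions: H2 (1 atm), 10% Pd/C, EtOAc–MeOH, rt
Reagents that add atoms: none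
Why: Catalytic hydrogenolysis should cleave both aryl benzyl ethers while the diarylmethane, the aryl methyl ether and the arenes are stable at 1 atm and room temperature.

Compound list
1 | 3-[4-(benzyloxy)phenyl]propanoic acid | OC(=O)CCc1ccc(OCc2ccccc2)cc1 | starting material
2 | 3-[4-(benzyloxy)phenyl]propanoyl chloride | ClC(=O)CCc1ccc(OCc2ccccc2)cc1 | intermediate
3 | ethoxyacetylene | CCOC#C | starting material
4 | 3-[4-(benzyloxy)phenyl]prop-1-en-1-one ([4-(benzyloxy)benzyl]ketene) | O=C=CCc1ccc(OCc2ccccc2)cc1 | intermediate (not isolated)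
5 | rac-4-[4-(benzyloxy)benzyl]-3-ethoxycyclobut-2-en-1-one | CCOC1=CC(=O)C1Cc1ccc(OCc2ccccc2)cc1 | intermediate
6 | 2-(2-hydroxyphenyl)ethanol | OCCc1ccccc1O | starting material
7 | 2-[2-(benzyloxy)phenyl]ethan-1-ol | OCCc1ccccc1OCc1ccccc1 | intermediate
8 | 1-(benzyloxy)-2-(2-bromoethyl)benzene | BrCCc1ccccc1OCc1ccccc1 | intermediate
9 | {2-[2-(benzyloxy)phenyl]ethyl}magnesium bromide | Br[Mg]CCc1ccccc1OCc1ccccc1 | intermediate (not isolated)
10 | 4-[4-(benzyloxy)benzyl]-1-{2-[2-(benzyloxy)phenyl]ethyl}-3-ethoxycyclobut-2-en-1-ol (magnesium alkoxide in the flask, racemic mixture of diastereomers) | CCOC1=CC(O)(CCc2ccccc2OCc2ccccc2)C1Cc1ccc(OCc2ccccc2)cc1 | intermediate (not isolated)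
11 | rac-4-[4-(benzyloxy)benzyl]-3-{2-[2-(benzyloxy)phenyl]ethyl}cyclobut-2-en-1-one | O=C1C=C(CCc2ccccc2OCc2ccccc2)C1Cc1ccc(OCc2ccccc2)cc1 | intermediate (key-step precursor)
12 | ethyl formate | CCOC=O | starting material
13 | lithium 2,2-dibromoethenolate | [Li+].[O-]C=C(Br)Br | intermediate (not isolated)
14 | lithium ethynolate | [Li+].[O-]C#C | intermediate (not isolated)
15 | (triisopropylsiloxy)ethyne | C#CO[Si](C(C)C)(C(C)C)C(C)C | intermediate
16 | (3E)-5-[4-(benzyloxy)phenyl]-3-{2-[2-(benzyloxy)phenyl]ethyl}penta-1,3-dien-1-one | O=C=C/C(CCc1ccccc1OCc1ccccc1)=C/Cc1ccc(OCc2ccccc2)cc1 | intermediate (not isolated)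
17 | rac-4-{(2E)-1-[4-(benzyloxy)phenyl]-5-[2-(benzyloxy)phenyl]pent-2-en-3-yl}-3-(triisopropylsiloxy)cyclobut-2-en-1-one | O=C1C=C(O[Si](C(C)C)(C(C)C)C(C)C)C1/C(CCc1ccccc1OCc1ccccc1)=C/Cc1ccc(OCc2ccccc2)cc1 | intermediate (not isolated)
18 | (3E,5E)-7-[4-(benzyloxy)phenyl]-5-{2-[2-(benzyloxy)phenyl]ethyl}-3-(triisopropylsiloxy)hepta-1,3,5-trien-1-one (ketene and alkenyl groups cis across C3=C4) | O=C=C/C(O[Si](C(C)C)(C(C)C)C(C)C)=C\C(CCc1ccccc1OCc1ccccc1)=C\Cc1ccc(OCc2ccccc2)cc1 | intermediate (not isolated)
19 | rac-6-[4-(benzyloxy)benzyl]-5-{2-[2-(benzyloxy)phenyl]ethyl}-3-(triisopropylsiloxy)cyclohexa-2,4-dien-1-one | O=C1C=C(O[Si](C(C)C)(C(C)C)C(C)C)C=C(CCc2ccccc2OCc2ccccc2)C1Cc1ccc(OCc2ccccc2)cc1 | intermediate (not isolated)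
20 | 2-[4-(benzyloxy)benzyl]-3-{2-[2-(benzyloxy)phenyl]ethyl}-5-(triisopropylsiloxy)phenol | Oc1cc(O[Si](C(C)C)(C(C)C)C(C)C)cc(CCc2ccccc2OCc2ccccc2)c1Cc1ccc(OCc2ccccc2)cc1 | intermediate (key-step product)
21 | 2-[4-(benzyloxy)benzyl]-3-{2-[2-(benzyloxy)phenyl]ethyl}-1-methoxy-5-(triisopropylsiloxy)benzene | COc1cc(O[Si](C(C)C)(C(C)C)C(C)C)cc(CCc2ccccc2OCc2ccccc2)c1Cc1ccc(OCc2ccccc2)cc1 | intermediate
22 | 4-[4-(benzyloxy)benzyl]-3-{2-[2-(benzyloxy)phenyl]ethyl}-5-methoxyphenol | COc1cc(O)cc(CCc2ccccc2OCc2ccccc2)c1Cc1ccc(OCc2ccccc2)cc1 | intermediate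
23 | 3-[2-(2-hydroxyphenyl)ethyl]-4-(4-hydroxybenzyl)-5-methoxyphenol (achiral) | COc1cc(O)cc(CCc2ccccc2O)c1Cc1ccc(O)cc1 | target

Total step count: 10. Longest linear sequence: 7 steps (steps 3, 4, 5, 7, 8, 9, 10 from 6; equally steps 1, 2, 5, 7, 8, 9, 10 from 1).

Steps most likely to fail

Step 7. The vinylketene may not be captured fast enough, because the ynol silyl ether can be lost by thermal oxygen-to-carbon silyl shift or oligomerisation. The cascade may also stall before the second ring opening. The fallback is the complementary benzannulation in which the methyl ether is born on the alkyne. It sets out from ethoxyacetylene 3 and Grignard reagent 9 and comes back at phenol 22, so that steps 7 to 9 are not needed.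
- Ethoxyacetylene 3 is lithiated (n-BuLi, THF, –78 °C) to lithium ethoxyacetylide F1.
- F1 is alkylated with 4-(benzyloxy)benzyl bromide (THF–DMPU) to 1-(benzyloxy)-4-(3-ethoxyprop-2-yn-1-yl)benzene F2.
- [2+2] cycloaddition with ketene gas (CH2Cl2, 0 °C) gives 2-[4-(benzyloxy)benzyl]-3-ethoxycyclobut-2-en-1-one F3.
- Grignard reagent 9 adds to F3 to give the cyclobutenol adduct F4, and dilute HCl converts this into 2-[4-(benzyloxy)benzyl]-3-{2-[2-(benzyloxy)phenyl]ethyl}cyclobut-2-en-1-one F5.
- Heating F5 with methoxyacetylene (toluene, 80 °C) should run the same pericyclic cascade through vinylketene F6, vinylcyclobutenone F7, dienylketene F8 and cyclohexadienone F9. The methoxy carbon becomes C1 and the ketene carbon becomes C3, and the product is 22 directly.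

Step 6. The ambident parent ynolate may be silylated on carbon to give a silylketene, or the carbenoid rearrangement may be inefficient for a formate-derived enolate. The fallback fixes the O–Si bond before the triple bond is made. It sets out from ethyl formate 12 and comes back at alkyne 15.
- The first stage of step 6 is run as far as enolate 13.
- 13 is trapped on oxygen with TIPSOTf to give (2,2-dibromoethenyloxy)triisopropylsilane F10, which is isolated.
- n-BuLi (2 equiv, THF, –78 °C) should then effect bromine–lithium exchange and Fritsch–Buttenberg–Wiechell 1,2-shift (the second stage of a Corey–Fuchs sequence) to lithium (triisopropylsiloxy)ethynide F11.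
- F11 is protonated with acetic acid at –78 °C to give 15.

Step 2. Amine-mediated dimerisation of the aldoketene may outrun its cycloaddition to the alkyne. The fallback replaces the ketene by a keteniminium ion and builds the cyclobutenone in one cycloaddition. It sets out from acid chloride 2 and bromide 8 and comes back at cyclobutenone 11, so that steps 2 and 5 are not needed.
- 2 and dimethylamine give N,N-dimethyl-3-[4-(benzyloxy)phenyl]propanamide F12.
- 8 and lithium acetylide–ethylenediamine complex (DMSO, rt) give 1-(benzyloxy)-2-(but-3-yn-1-yl)benzene F13.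
- Tf2O and 2,4,6-collidine (CH2Cl2, –20 °C → reflux) convert F12 into the aldoketeniminium triflate F14.
- F14 undergoes Ghosez [2+2] cycloaddition with F13 to give cyclobuteniminium triflate F15. The terminal alkyne carbon bonds to the iminium carbon, so the arylethyl group ends on ring carbon 3 and the benzyl group on ring carbon 4.
- Aqueous hydrolysis of F15 gives 11.

Further compounds
F1 | step 7 | lithium ethoxyacetylide | [Li]C#COCC
F2 | step 7 | 1-(benzyloxy)-4-(3-ethoxyprop-2-yn-1-yl)benzene | CCOC#CCc1ccc(OCc2ccccc2)cc1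
F3 | step 7 | 2-[4-(benzyloxy)benzyl]-3-ethoxycyclobut-2-en-1-one | CCOC1=C(Cc2ccc(OCc3ccccc3)cc2)C(=O)C1
F4 | step 7 | rac-2-[4-(benzyloxy)benzyl]-1-{2-[2-(benzyloxy)phenyl]ethyl}-3-ethoxycyclobut-2-en-1-ol | CCOC1=C(Cc2ccc(OCc3ccccc3)cc2)C(O)(CCc2ccccc2OCc2ccccc2)C1
F5 | step 7 | 2-[4-(benzyloxy)benzyl]-3-{2-[2-(benzyloxy)phenyl]ethyl}cyclobut-2-en-1-one | O=C1CC(CCc2ccccc2OCc2ccccc2)=C1Cc1ccc(OCc2ccccc2)cc1
F6 | step 7 | 2-[4-(benzyloxy)benzyl]-5-[2-(benzyloxy)phenyl]-3-methylidenepent-1-en-1-one | O=C=C(Cc1ccc(OCc2ccccc2)cc1)C(=C)CCc1ccccc1OCc1ccccc1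
F7 | step 7 | rac-4-[4-(benzyloxy)benzyl]-4-{4-[2-(benzyloxy)phenyl]but-1-en-2-yl}-3-methoxycyclobut-2-en-1-one | COC1=CC(=O)C1(Cc1ccc(OCc2ccccc2)cc1)C(=C)CCc1ccccc1OCc1ccccc1
F8 | step 7 | (3E)-4-[4-(benzyloxy)benzyl]-7-[2-(benzyloxy)phenyl]-3-methoxy-5-methylidenehepta-1,3-dien-1-one | O=C=C/C(OC)=C(/Cc1ccc(OCc2ccccc2)cc1)\C(=C)CCc1ccccc1OCc1ccccc1
F9 | step 7 | 4-[4-(benzyloxy)benzyl]-5-{2-[2-(benzyloxy)phenyl]ethyl}-3-methoxycyclohexa-2,4-dien-1-one | O=C1C=C(OC)C(Cc2ccc(OCc3ccccc3)cc2)=C(CCc2ccccc2OCc2ccccc2)C1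
F10 | step 6 | (2,2-dibromoethenyloxy)triisopropylsilane | BrC(Br)=CO[Si](C(C)C)(C(C)C)C(C)C
F11 | step 6 | lithium (triisopropylsiloxy)ethynide | [Li]C#CO[Si](C(C)C)(C(C)C)C(C)C
F12 | step 2 | N,N-dimethyl-3-[4-(benzyloxy)phenyl]propanamide | CN(C)C(=O)CCc1ccc(OCc2ccccc2)cc1
F13 | step 2 | 1-(benzyloxy)-2-(but-3-yn-1-yl)benzene | C#CCCc1ccccc1OCc1ccccc1
F14 | step 2 | N-{3-[4-(benzyloxy)phenyl]prop-1-en-1-ylidene}-N-methylmethanaminium triflate | C[N+](C)=C=CCc1ccc(OCc2ccccc2)cc1.[O-]S(=O)(=O)C(F)(F)F
F15 | step 2 | rac-N-(4-[4-(benzyloxy)benzyl]-3-{2-[2-(benzyloxy)phenyl]ethyl}cyclobut-2-en-1-ylidene)-N-methylmethanaminium triflate | C[N+](C)=C1C=C(CCc2ccccc2OCc2ccccc2)C1Cc1ccc(OCc2ccccc2)cc1.[O-]S(=O)(=O)C(F)(F)F
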